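## Structural features

The target is a cis-fused decalin. Ring A (C1–C2–C3–C4–C5–C10) and ring B (C5–C6–C7–C8–C9–C10) share the C5–C10 bond; C4 carries a methyl (C15), quaternary C5 the angular methyl (C14), C8 is a ketone and C7 carries an isopropenyl group. Five of the six stereocentres are contiguous (C3, C4, C5, C10, C9) and the sixth (C7) lies across the ketone. On the usual drawing the two methyls, H-10, the C9 oxygen and the isopropenyl group are β and only the C3 oxygen is α, so in the stable chair–chair conformer every substituent except the angular methyl is equatorial. The fragile parts are the β,γ-unsaturated ketone (C7 epimerises and C11=C12 can drift into conjugation), the α-acyloxy ketone at C9, and the tiglate (O3) and senecioate (O9) esters; these exclude strong base, catalytic hydrogenation and nucleophilic hydride late in the route. The real difficulty is quaternary C5, flanked by stereocentres on both sides (cis-vicinal methyls at C4/C5, cis fusion at C5/C10), together with telling C7 from C9 on either side of the C8 ketone. The key step uses the 1,4-relationship of the C8 carbonyl and C5: ring B is a reduced 4-methyl-4-alkylcyclohexa-2,5-dienone whose β-carbons C6 and C10 are equivalent until ring A closes on one of them through C1–C10. A second relationship decides how C3 must be carried through that closure: the C3 oxygen and C6 are cis (1,3) across ring A.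

## Logic of the disconnections

34 to 32, then 32 to 30 and 31: C6=C7 is restored and the C7–C11 bond is cut. The epimerisable, isomerisable C7 centre is made last so that no later step can disturb it. This removes one stereocentre and the isopropenyl group and leaves an α-iodoenone. The forward steps must couple under neutral conditions and then reduce the enone without touching two unsaturated esters, with protonation at C7 and not at C12.

30 to 29 to 27: the senecioyl C–O bond and then the C9–O bond are cut. In 27, C9 is the only enolisable carbon (C7 is sp2, C5 is quaternary), so the regiochemistry costs nothing. The oxidant must come from the β face, and the acylation must not shift the ester double bond.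

27 to 26 to 25: the two hydrogens on C1 and C2 and the iodine on C7 are removed. The iodine is the coupling handle and also makes C6=C7 trisubstituted, so the C1=C2 bond left by the ring closure can be reduced beside it. The reductant must separate a cis-disubstituted alkene from a trisubstituted iodoalkene and a tiglate.

25 to 23 to 22: the C3–O bond of the tiglate is cut with inversion, then the silyl group is added back. The ring closure needs the C3 oxygen β (next paragraph); an allylic Mitsunobu esterification corrects it and installs the ester in one step. The forward step must be SN2 at C3, not elimination or SN2′.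

22 to 19 (key): C1–C10 is cut. Ring A and the stereocentres C5 and C10 disappear, leaving a symmetric dienone with two side-chain stereocentres and a Z-iodoalkene. The closure must choose the arm that puts the C5 methyl cis to the C4 methyl. Because the new bond forms axial on ring B, ring A closes through a chair in which the spectator arm C6 is axial and the C5 methyl equatorial; the cis-dimethyl product therefore needs the C4 methyl axial. A C3 silyloxy group is equatorial in that chair only if it is cis to the C4 methyl (3β). A 3α-silyloxy group would have to sit axial, 1,3 to the spectator arm and beside palladium, and would steer the closure to the wrong arm. So 19 carries the 3β ether.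

19 to 18, then 18 to 14 and 15: the C6=C7 unsaturation is removed, then C9=C10 and C5–C6 are cut (annulation in reverse). Ring B comes from methyl vinyl ketone and an α-branched aldehyde. C5 is stereogenic in 14 to 18 but not in 19, so its configuration is irrelevant. The Michael step must build a quaternary carbon beside a tertiary one.

14 to 13 to 12 to 11: functional-group changes only (aldehyde from alcohol, Z-iodoalkene from iodoalkyne, iodoalkyne from alkynylsilane). The alkyne is carried masked and turned into the Z-iodide at the one stage where the molecule has no other C=C bond. The syn semireduction must not over-reduce.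

11 to 9 to 8: the C5–C10 bond is cut (one-carbon unit). The homologation goes through an alkene because 8 is a β-silyloxy ketone with an α-stereocentre (C4), which a basic ylide could enolise or eliminate. The methylenation must be non-basic.

8 to 7 to 6, then 6 to 1 and 2: the ketone goes back to the vinyl group, the silyl group is removed, and C3–C4 is cut. This gives two commercial fragments and sets C3 and C4 in one reagent-controlled step. It must be anti-selective and enantioselective.

## Other disconnections considered

Alternative 1: Cut: C5–C6, with the C3–C8 bond of a cage precursor broken in the same event. Forward: the vinyl carbinol A1 (from oxidative dearomatisation of a dimethylguaiacol, cycloaddition and vinyl addition) would rearrange as its potassium alkoxide (KH, 18-crown-6) by a [3,3] shift to A2.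
- In its favour: the shift is concerted and suprafacial, so the cis fusion and the C5/C10 relationship follow from the cage geometry with no choice between arms; on this point it is the better plan. A2 would be reached in about four steps against eleven for 22 (better). Its C9 acetal blocks enolisation on that side, so C7 is the only α-carbon of the C8 ketone; this is equal to or better than the iodoenone solution of the chosen plan.
- Against it here: A2 has no oxygen at C3 and no stereocentre at C4, and nothing in A2 guarantees hydroboration of C3=C4 from the α face. C9 arrives at the ketone oxidation level next to C8, so unmasking gives a 1,2-dione that must be reduced regio- and stereoselectively. A1 would be racemic without an auxiliary or a resolution, whereas the chosen plan takes its absolute configuration from a reagent-controlled crotylboration.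
- Comparison: it handles ring B better and ring A worse; it is shorter to the bicycle but probably longer and less certain after it.

Alternative 2: Cut: C1–C2 and C5–C10. Forward: the acyclic trienone A3 would cyclise on heating or with Me2AlCl to A4, closing both rings and setting C5 and C10 together.
- In its favour: the largest gain per step (two rings and two bonds against one bond in step 11; better). C7 with its isopropenyl group and the C8 oxygen are already in the chain, so no late work at C7 is needed (better than steps 14, 18 and 19). The silyl enol ether delivers the C3 carbonyl.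
- Against it here: the diene terminus C5 is fully substituted with a methyl pointing inward in the reactive conformer, and C4 carries another methyl, so the cycloaddition should be slow while the vinyl ketone polymerises. The cis fusion rests on an endo/exo preference that a four-atom tether controls only weakly, whereas in step 11 it is enforced by geometry (chosen plan better). Both plans leave the configuration of C5 relative to existing centres to a conformational preference (equal). In A4 the ring B oxygens are transposed with respect to 34 (ether oxygen on C8, ketone on C9), which costs a reduction, an acylation, a deprotection and an oxidation; C4 is still to be set by protonation.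
- Comparison: A3 is not obviously shorter to make than 19, so the step count is likely comparable, with the risk concentrated in one step in both plans.

Alternative 3: Cut: C3–C4 and C4–C5 (the C4 methine with its methyl is inserted between carbonyl C3 and quaternary C5). Forward: A5, the monoketal of the hydrogenated bicyclic dione that proline catalysis supplies in enantiopure form, would add 1,1-dibromoethyllithium at the cyclopentanone; n-BuLi would then generate the β-oxido carbenoid, in which C5 migrates to give A6.
- In its favour: the absolute configuration and quaternary C5 come from a cheap organocatalytic annulation, so C5 needs no selective step at all (better). The cis fusion rests on a hydrogenation (equal). The C3 ketone sits where the tiglate must go, and A6 would be about four steps from a commercial dione (better).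
- Against it here: migration of C5 rather than C2, and the C4 configuration, are preferences only. After ketal removal ring B is a plain cyclohexanone whose α-methylenes C7 and C9 are not differentiated; the enone left by step 11 does this in the chosen plan. The C3 ketone must still be reduced to the 3α alcohol.
- Comparison: a shorter and stereochemically safer entry to the carbon skeleton, but the steps saved would probably be spent again on ring B.

Key step: step 11

Remarks on the chemistry (assumptions):
- Locants are those of the target; α/β refer to the usual drawing with the C5 methyl β; "decal" names use these locants.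
- The crotylborane made from (−)-α-pinene is taken to add to the Re face of the aldehyde, as this reagent class does with simple aldehydes.
- Compounds 10 to 18 are mixtures of C5 epimers; this centre becomes non-stereogenic in 19 and is left unspecified in the SMILES.
- Phosphine ligands are not drawn in 20, 21 and 33.

Step 1
Reactants: 1 3-(trimethylsilyl)prop-2-ynal; 2 trans-but-2-ene
Product: 6 (3R,4R)-4-methyl-1-(trimethylsilyl)hex-5-en-1-yn-3-ol, via (E)-crotylpotassium 3 (not isolated), via (E)-crotyldiisopinocampheylborane 4 (not isolated), via the borinate ester of the adduct 5 (not isolated)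
Conditions: 2, n-BuLi, KOt-Bu, THF, −78 to −45 °C; (+)-Ipc2BOMe [from (−)-α-pinene], −78 °C; BF3·OEt2; 1, −78 °C; then ethanolamine, rt
Reagents that add atoms: none
Why: Brown crotylboration: the E-crotylborane reacts through a closed chair-like six-membered transition state, so the E geometry becomes the anti C3/C4 relationship, and the isopinocampheyl groups direct attack to the Re face of the aldehyde, setting C3 (R) and C4 (R). C4 has the configuration of the target; C3 is deliberately its epimer and is inverted in step 13.

Step 2
Reactants: 6 (3R,4R)-4-methyl-1-(trimethylsilyl)hex-5-en-1-yn-3-ol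
Product: 7 (3R,4R)-3-(tert-butyldimethylsilyloxy)-4-methyl-1-(trimethylsilyl)hex-5-en-1-yne
Conditions: TBSCl, imidazole, DMF, rt
Reagents that add atoms: tert-butyldimethylsilyl chloride, CC(C)(C)[Si](C)(C)Cl
Why: Standard silylation of a secondary propargylic alcohol; the bulky silyl ether is also the group that later controls the ring closure.

Step 3
Reactants: 7 (3R,4R)-3-(tert-butyldimethylsilyloxy)-4-methyl-1-(trimethylsilyl)hex-5-en-1-yne
Product: 8 (3S,4R)-4-(tert-butyldimethylsilyloxy)-3-methyl-6-(trimethylsilyl)hex-5-yn-2-one
Conditions: PdCl2 (10 mol%), CuCl, O2 (1 atm), DMF/H2O 7:1, rt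
Reagents that add atoms: water, O
Why: Wacker oxidation of the terminal alkene with Markovnikov selectivity gives the methyl ketone whose methyl becomes C14; the near-neutral medium leaves the α-stereocentre C4 and the β-silyloxy group alone, and the silyl-capped internal alkyne is not hydrated.

Step 4
Reactants: 8 (3S,4R)-4-(tert-butyldimethylsilyloxy)-3-methyl-6-(trimethylsilyl)hex-5-yn-2-one
Product: 9 (3R,4R)-4-(tert-butyldimethylsilyloxy)-2,3-dimethyl-6-(trimethylsilyl)hex-1-en-5-yne
Conditions: Zn, CH2Br2, TiCl4 (reagent preformed), THF/CH2Cl2, 0 °C to rt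
Reagents that add atoms: dibromomethane, BrCBr
Why: Non-basic carbonyl methylenation with the zinc/titanium methylene reagent, chosen because a basic ylide could enolise C4 or eliminate the β-silyloxy group of 8; the new methylene carbon becomes C10.

Step 5
Reactants: 9 (3R,4R)-4-(tert-butyldimethylsilyloxy)-2,3-dimethyl-6-(trimethylsilyl)hex-1-en-5-yne
Product: 11 (2RS,3R,4R)-4-(tert-butyldimethylsilyloxy)-2,3-dimethyl-6-(trimethylsilyl)hex-5-yn-1-ol, via the B-alkyl-9-BBN adduct 10 (not isolated)
Conditions: 9-BBN, THF, 0 °C to rt; then H2O2, NaOAc, H2O, 0 °C to rt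
Reagents that add atoms: hydrogen peroxide, OO
Why: Anti-Markovnikov hydroboration of the 1,1-disubstituted alkene, which 9-BBN attacks much faster than a silylated internal alkyne, then buffered oxidation. The new C5 centre forms without control and does not matter.

Step 6
Reactants: 11 (2RS,3R,4R)-4-(tert-butyldimethylsilyloxy)-2,3-dimethyl-6-(trimethylsilyl)hex-5-yn-1-ol
Product: 12 (2RS,3R,4R)-4-(tert-butyldimethylsilyloxy)-6-iodo-2,3-dimethylhex-5-yn-1-ol
Conditions: N-iodosuccinimide, AgNO3 (10 mol%), DMF, rt, dark
Reagents that add atoms: N-iodosuccinimide, O=C1CCC(=O)N1I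
Why: Silver-catalysed iododesilylation of an alkynylsilane, a direct C–Si to C–I exchange through the silver acetylide; a free primary alcohol and a silyl ether are tolerated.

Step 7
Reactants: 12 (2RS,3R,4R)-4-(tert-butyldimethylsilyloxy)-6-iodo-2,3-dimethylhex-5-yn-1-ol
Product: 13 (2RS,3R,4R,5Z)-4-(tert-butyldimethylsilyloxy)-6-iodo-2,3-dimethylhex-5-en-1-ol
Conditions: 2-nitrobenzenesulfonohydrazide, Et3N, THF/i-PrOH, rt
Reagents that add atoms: none
Why: Diimide semireduction of a 1-iodoalkyne: concerted syn transfer of two hydrogens gives the Z-iodoalkene, which the ring closure needs so that C3 and palladium are cis on the alkene. It is done here because 12 has no other C=C bond.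

Step 8
Reactants: 13 (2RS,3R,4R,5Z)-4-(tert-butyldimethylsilyloxy)-6-iodo-2,3-dimethylhex-5-en-1-ol
Product: 14 (2RS,3R,4R,5Z)-4-(tert-butyldimethylsilyloxy)-6-iodo-2,3-dimethylhex-5-enal
Conditions: triacetoxyperiodinane (DMP), CH2Cl2, rt
Reagents that add atoms: none
Why: Periodinane oxidation of a primary alcohol to the aldehyde under neutral conditions; silyl ether and iodoalkene are inert, and the oxygen on C3 is γ to the carbonyl, so no β-elimination is possible.

Step 9
Reactants: 14 (2RS,3R,4R,5Z)-4-(tert-butyldimethylsilyloxy)-6-iodo-2,3-dimethylhex-5-enal; 15 but-3-en-2-one (methyl vinyl ketone)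
Product: 18 (4RS)-4-[(2R,3R,4Z)-3-(tert-butyldimethylsilyloxy)-5-iodopent-4-en-2-yl]-4-methylcyclohex-2-en-1-one, via the pyrrolidine enamine 16 (not isolated), via the keto-aldehyde 17 (not isolated)
Conditions: pyrrolidine (1.1 equiv), 4 Å MS, toluene, rt; 15, rt to 50 °C; then AcOH, NaOAc, H2O, 80 °C
Reagents that add atoms: none
Why: Stork enamine Michael addition of an α-branched aldehyde to methyl vinyl ketone builds quaternary C5 (C5–C6 bond); hydrolysis and intramolecular aldol condensation (C9=C10) complete a Robinson-type annulation to the 4,4-disubstituted cyclohexenone. Both C5 epimers are used.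

Step 10
Reactants: 18 (4RS)-4-[(2R,3R,4Z)-3-(tert-butyldimethylsilyloxy)-5-iodopent-4-en-2-yl]-4-methylcyclohex-2-en-1-one
Product: 19 4-[(2R,3R,4Z)-3-(tert-butyldimethylsilyloxy)-5-iodopent-4-en-2-yl]-4-methylcyclohexa-2,5-dien-1-one
Conditions: IBX (3 equiv), DMSO/toluene 1:2, 75 °C
Reagents that add atoms: none
Why: IBX dehydrogenation through the enol at C7, the only enolisable α-carbon, gives the cross-conjugated dienone, which cannot aromatise because C5 is quaternary. C5 loses its stereogenicity, so both epimers of 18 converge on one prochiral compound.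

Step 11
Reactants: 19 4-[(2R,3R,4Z)-3-(tert-butyldimethylsilyloxy)-5-iodopent-4-en-2-yl]-4-methylcyclohexa-2,5-dien-1-one
Product: 22 (10βH)-3β-(tert-butyldimethylsilyloxy)-4β,5β-dimethyldecal-1,6-dien-8-one, via the alkenylpalladium iodide 20 (not isolated), via the palladium enolate 21 (not isolated)
Conditions: Pd(OAc)2 (10 mol%), PPh3 (25 mol%), HCO2Na (3 equiv), Et4NCl (1 equiv), DMF, 60 °C
Reagents that add atoms: none
Why: Zerovalent palladium, formed from Pd(OAc)2, PPh3 and formate, inserts into the C1–I bond with retention of the Z geometry to give 20; the alkenyl–palladium bond then adds syn across C9=C10 of one enone arm in a 6-exo-trig closure of ring A to give 21, which has no syn β-hydrogen (H-10 is anti to palladium) and is reduced by formate (decarboxylation to a palladium hydride, then C–H reductive elimination), so the net result is conjugate addition. This is an intramolecular reductive Heck reaction, of the type known for alkenyl iodides adding to enones and for aryl halides desymmetrising 4,4-disubstituted cyclohexadienones. C10: the tether reaches the β-carbon only from the dienone face that carries C4, so C1 and C4 end up cis and the fusion is necessarily cis (H-10 and the C5 methyl on the same face). C5: its configuration is fixed by which of the two diastereotopic arms is attacked; the C1–C10 bond forms perpendicular to the enone plane (axial on ring B), so ring A closes through a chair with the spectator arm C6 axial and the C5 methyl equatorial. The arm is chosen so that the bulky C3 silyloxy group stays equatorial, away from palladium (cis to C3 on the Z-alkenyl unit) and from the axial spectator arm; with the (2R,3R) side chain this puts the C4 methyl axial (one 1,3-contact, with H-10) and hence cis to the C5 methyl, as the target needs. A 3α-silyl ether would need its oxygen axial in the same transition state, which is why C3 is carried as the 3β epimer and inverted in step 13. The step also needs ring closure to outrun direct formate reduction of 20, which the intramolecular 6-exo insertion should ensure, and the allylic silyl ether, unlike an allylic ester, is not ionised by zerovalent palladium.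

Step 12
Reactants: 22 (10βH)-3β-(tert-butyldimethylsilyloxy)-4β,5β-dimethyldecal-1,6-dien-8-one
Product: 23 (10βH)-3β-hydroxy-4β,5β-dimethyldecal-1,6-dien-8-one
Conditions: HF·pyridine, pyridine, THF, 0 °C to rt
Reagents that add atoms: none
Why: Fluoride cleavage of the silyl ether under buffered acidic conditions that leave the enone alone. The 3β-hydroxyl is trans to C6 across ring A and cannot add to the enone.

Step 13
Reactants: 23 (10βH)-3β-hydroxy-4β,5β-dimethyldecal-1,6-dien-8-one
Product: 25 (10βH)-4β,5β-dimethyl-8-oxodecal-1,6-dien-3α-yl (E)-2-methylbut-2-enoate, via the alkoxyphosphonium tiglate 24 (not isolated)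
Conditions: tiglic acid, PPh3, DIAD, toluene, −20 to 0 °C
Reagents that add atoms: tiglic acid, C/C=C(\C)C(=O)O
Why: Mitsunobu esterification: the allylic alkoxyphosphonium ion 24 is displaced by tiglate in an SN2 reaction with inversion, giving the 3α ester of the target and installing the tiglate in the same step. The carboxylate approaches the α face, anti to the leaving group and away from the C4 and C5 methyls, and it is done before step 14 because PPh3 would attack an α-iodoenone.

Step 14
Reactants: 25 (10βH)-4β,5β-dimethyl-8-oxodecal-1,6-dien-3α-yl (E)-2-methylbut-2-enoate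
Product: 26 (10βH)-7-iodo-4β,5β-dimethyl-8-oxodecal-1,6-dien-3α-yl (E)-2-methylbut-2-enoate
Conditions: I2, pyridine, CH2Cl2, 0 °C to rt
Reagents that add atoms: iodine, II
Why: α-Iodination of a cyclic enone by pyridine-assisted addition, iodination and elimination; C7 is the only position that can react. The iodine also makes C6=C7 trisubstituted before step 15.

Step 15
Reactants: 26 (10βH)-7-iodo-4β,5β-dimethyl-8-oxodecal-1,6-dien-3α-yl (E)-2-methylbut-2-enoate
Product: 27 (10βH)-7-iodo-4β,5β-dimethyl-8-oxodecal-6-en-3α-yl (E)-2-methylbut-2-enoate
Conditions: KO2CN=NCO2K, AcOH, MeOH/CH2Cl2, rt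
Reagents that add atoms: none
Why: Diimide reduces the cis-disubstituted C1=C2 bond; the trisubstituted iodoalkene of the enone and the trisubstituted tiglate double bond react far more slowly. Diimide, unlike catalytic hydrogenation, leaves the C–I bond intact.

Step 16
Reactants: 27 (10βH)-7-iodo-4β,5β-dimethyl-8-oxodecal-6-en-3α-yl (E)-2-methylbut-2-enoate
Product: 29 (10βH)-9β-hydroxy-7-iodo-4β,5β-dimethyl-8-oxodecal-6-en-3α-yl (E)-2-methylbut-2-enoate, via the potassium dienolate 28 (not isolated)
Conditions: KN(SiMe3)2, THF, −78 °C; 2-(phenylsulfonyl)-3-phenyloxaziridine, −78 °C; aq. NH4Cl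
Reagents that add atoms: 2-(phenylsulfonyl)-3-phenyloxaziridine, O=S(=O)(N1OC1c1ccccc1)c1ccccc1
Why: Kinetic α′-deprotonation can occur only at C9 (C7 is sp2, C5 quaternary), and the enolate is hydroxylated by the N-sulfonyloxaziridine. Ring A, through axial C4 (1,3 to C9), covers the α face of ring B, so oxygen should enter from the β face to give the equatorial 9β alcohol, which is also the more stable epimer.

Step 17
Reactants: 29 (10βH)-9β-hydroxy-7-iodo-4β,5β-dimethyl-8-oxodecal-6-en-3α-yl (E)-2-methylbut-2-enoate
Product: 30 (10βH)-7-iodo-4β,5β-dimethyl-9β-(3-methylbut-2-enoyloxy)-8-oxodecal-6-en-3α-yl (E)-2-methylbut-2-enoate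
Conditions: 3-methylbut-2-enoyl chloride, pyridine, DMAP (cat.), CH2Cl2, 0 °C
Reagents that add atoms: 3-methylbut-2-enoyl chloride, CC(C)=CC(=O)Cl
Why: Acylation of the secondary α-hydroxy ketone; pyridine is used instead of a trialkylamine so that the acid chloride is not deconjugated through a vinylketene.

Step 18
Reactants: 30 (10βH)-7-iodo-4β,5β-dimethyl-9β-(3-methylbut-2-enoyloxy)-8-oxodecal-6-en-3α-yl (E)-2-methylbut-2-enoate; 31 tributyl(prop-1-en-2-yl)stannane
Product: 32 9β-(3-methylbut-2-enoyloxy)-8-oxo-10βH-eremophila-6,11-dien-3α-yl (E)-2-methylbut-2-enoate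
Conditions: Pd2(dba)3 (5 mol%), AsPh3 (20 mol%), CuI (10 mol%), NMP, rt
Reagents that add atoms: none
Why: Stille coupling of an α-iodoenone with an alkenylstannane forms C7–C11; it needs no base, which spares the α-acyloxy ketone and both esters, and there is no longer an allylic ester that zerovalent palladium could ionise.

Step 19
Reactants: 32 9β-(3-methylbut-2-enoyloxy)-8-oxo-10βH-eremophila-6,11-dien-3α-yl (E)-2-methylbut-2-enoate
Product: 34 (3R,4R,5R,7R,9R,10S)-9β-(3-methylbut-2-enoyloxy)-8-oxo-10βH-eremophil-11-en-3α-yl (E)-2-methylbut-2-enoate, via the copper enolate 33 (not isolated)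
Conditions: [(Ph3P)CuH]6 (0.4 equiv), toluene, H2O (3 equiv), rt; aq. NH4Cl
Reagents that add atoms: none
Why: Copper hydride conjugate reduction: hydride adds to C6 of the enone only, since the β-substituted trisubstituted enoates are much poorer acceptors, and the copper dienolate 33 is protonated at C7 (kinetic α-protonation) to give the β,γ-unsaturated ketone. The 7β epimer has the isopropenyl group equatorial, whereas in the 7α epimer it would be 1,3-diaxial to C4, so 7β is expected as the stable product.

Compound list

1 | 3-(trimethylsilyl)prop-2-ynal | C[Si](C)(C)C#CC=O | starting material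
2 | trans-but-2-ene | C/C=C/C | starting material
3 | (E)-crotylpotassium | [K+].[CH2-]/C=C/C | intermediate (not isolated)
4 | (E)-crotyldiisopinocampheylborane, isopinocampheyl groups from (−)-α-pinene | C/C=C/CB([C@H]1C[C@H]2C[C@@H]([C@@H]1C)C2(C)C)[C@H]1C[C@H]2C[C@@H]([C@@H]1C)C2(C)C | intermediate (not isolated)
5 | diisopinocampheylborinate ester of 6 | C=C[C@@H](C)[C@@H](OB([C@H]1C[C@H]2C[C@@H]([C@@H]1C)C2(C)C)[C@H]1C[C@H]2C[C@@H]([C@@H]1C)C2(C)C)C#C[Si](C)(C)C | intermediate (not isolated)
6 | (3R,4R)-4-methyl-1-(trimethylsilyl)hex-5-en-1-yn-3-ol | C=C[C@@H](C)[C@@H](O)C#C[Si](C)(C)C | intermediate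
7 | (3R,4R)-3-(tert-butyldimethylsilyloxy)-4-methyl-1-(trimethylsilyl)hex-5-en-1-yne | C=C[C@@H](C)[C@@H](O[Si](C)(C)C(C)(C)C)C#C[Si](C)(C)C | intermediate
8 | (3S,4R)-4-(tert-butyldimethylsilyloxy)-3-methyl-6-(trimethylsilyl)hex-5-yn-2-one | CC(=O)[C@@H](C)[C@@H](O[Si](C)(C)C(C)(C)C)C#C[Si](C)(C)C | intermediate
9 | (3R,4R)-4-(tert-butyldimethylsilyloxy)-2,3-dimethyl-6-(trimethylsilyl)hex-1-en-5-yne | C=C(C)[C@@H](C)[C@@H](O[Si](C)(C)C(C)(C)C)C#C[Si](C)(C)C | intermediate
10 | B-alkyl-9-borabicyclo[3.3.1]nonane adduct of 9 (boron on C1 of the hexyne chain) | CC(CB1C2CCCC1CCC2)[C@@H](C)[C@@H](O[Si](C)(C)C(C)(C)C)C#C[Si](C)(C)C | intermediate (not isolated)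
11 | (2RS,3R,4R)-4-(tert-butyldimethylsilyloxy)-2,3-dimethyl-6-(trimethylsilyl)hex-5-yn-1-ol | OCC(C)[C@@H](C)[C@@H](O[Si](C)(C)C(C)(C)C)C#C[Si](C)(C)C | intermediate
12 | (2RS,3R,4R)-4-(tert-butyldimethylsilyloxy)-6-iodo-2,3-dimethylhex-5-yn-1-ol | OCC(C)[C@@H](C)[C@@H](O[Si](C)(C)C(C)(C)C)C#CI | intermediate
13 | (2RS,3R,4R,5Z)-4-(tert-butyldimethylsilyloxy)-6-iodo-2,3-dimethylhex-5-en-1-ol | OCC(C)[C@@H](C)[C@@H](O[Si](C)(C)C(C)(C)C)/C=C\I | intermediate
14 | (2RS,3R,4R,5Z)-4-(tert-butyldimethylsilyloxy)-6-iodo-2,3-dimethylhex-5-enal | O=CC(C)[C@@H](C)[C@@H](O[Si](C)(C)C(C)(C)C)/C=C\I | intermediate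
15 | but-3-en-2-one (methyl vinyl ketone) | CC(=O)C=C | starting material
16 | 1-[(3R,4R,5Z)-4-(tert-butyldimethylsilyloxy)-6-iodo-2,3-dimethylhexa-1,5-dienyl]pyrrolidine | C(=C(C)[C@@H](C)[C@@H](O[Si](C)(C)C(C)(C)C)/C=C\I)N1CCCC1 | intermediate (not isolated)
17 | (2RS)-2-[(2R,3R,4Z)-3-(tert-butyldimethylsilyloxy)-5-iodopent-4-en-2-yl]-2-methyl-5-oxohexanal | O=CC(C)(CCC(C)=O)[C@@H](C)[C@@H](O[Si](C)(C)C(C)(C)C)/C=C\I | intermediate (not isolated)
18 | (4RS)-4-[(2R,3R,4Z)-3-(tert-butyldimethylsilyloxy)-5-iodopent-4-en-2-yl]-4-methylcyclohex-2-en-1-one | O=C1C=CC(C)(CC1)[C@@H](C)[C@@H](O[Si](C)(C)C(C)(C)C)/C=C\I | intermediate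
19 | 4-[(2R,3R,4Z)-3-(tert-butyldimethylsilyloxy)-5-iodopent-4-en-2-yl]-4-methylcyclohexa-2,5-dien-1-one | O=C1C=CC(C)(C=C1)[C@@H](C)[C@@H](O[Si](C)(C)C(C)(C)C)/C=C\I | intermediate
20 | Z-alkenylpalladium iodide from 19 (divalent palladium on C1) | O=C1C=CC(C)(C=C1)[C@@H](C)[C@@H](O[Si](C)(C)C(C)(C)C)/C=C\[Pd]I | intermediate (not isolated)
21 | palladium enolate after ring closure (palladium on C9, α face) | O=C1C=C[C@@]2(C)[C@H](C=C[C@H](O[Si](C)(C)C(C)(C)C)[C@@H]2C)[C@@H]1[Pd]I | intermediate (not isolated)
22 | (10βH)-3β-(tert-butyldimethylsilyloxy)-4β,5β-dimethyldecal-1,6-dien-8-one | O=C1C=C[C@@]2(C)[C@H](C=C[C@H](O[Si](C)(C)C(C)(C)C)[C@@H]2C)C1 | intermediate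
23 | (10βH)-3β-hydroxy-4β,5β-dimethyldecal-1,6-dien-8-one | O=C1C=C[C@@]2(C)[C@H](C=C[C@H](O)[C@@H]2C)C1 | intermediate
24 | 3β-O-triphenylphosphonium derivative of 23, tiglate salt | C/C=C(\C)C(=O)[O-].O=C1C=C[C@@]2(C)[C@H](C=C[C@H](O[P+](c3ccccc3)(c3ccccc3)c3ccccc3)[C@@H]2C)C1 | intermediate (not isolated)
25 | (10βH)-4β,5β-dimethyl-8-oxodecal-1,6-dien-3α-yl (E)-2-methylbut-2-enoate | O=C1C=C[C@@]2(C)[C@H](C=C[C@@H](OC(=O)/C(C)=C/C)[C@@H]2C)C1 | intermediate
26 | (10βH)-7-iodo-4β,5β-dimethyl-8-oxodecal-1,6-dien-3α-yl (E)-2-methylbut-2-enoate | O=C1C(I)=C[C@@]2(C)[C@H](C=C[C@@H](OC(=O)/C(C)=C/C)[C@@H]2C)C1 | intermediate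
27 | (10βH)-7-iodo-4β,5β-dimethyl-8-oxodecal-6-en-3α-yl (E)-2-methylbut-2-enoate | O=C1C(I)=C[C@@]2(C)[C@H](CC[C@@H](OC(=O)/C(C)=C/C)[C@@H]2C)C1 | intermediate
28 | potassium 6,8-dienolate of 27 | IC1=C[C@@]2(C)[C@H](CC[C@@H](OC(=O)/C(C)=C/C)[C@@H]2C)C=C1[O-].[K+] | intermediate (not isolated)
29 | (10βH)-9β-hydroxy-7-iodo-4β,5β-dimethyl-8-oxodecal-6-en-3α-yl (E)-2-methylbut-2-enoate | IC1=C[C@@]2(C)[C@H](CC[C@@H](OC(=O)/C(C)=C/C)[C@@H]2C)[C@@H](O)C1=O | intermediate
30 | (10βH)-7-iodo-4β,5β-dimethyl-9β-(3-methylbut-2-enoyloxy)-8-oxodecal-6-en-3α-yl (E)-2-methylbut-2-enoate | IC1=C[C@@]2(C)[C@H](CC[C@@H](OC(=O)/C(C)=C/C)[C@@H]2C)[C@@H](OC(=O)C=C(C)C)C1=O | intermediate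
31 | tributyl(prop-1-en-2-yl)stannane | C=C(C)[Sn](CCCC)(CCCC)CCCC | starting material
32 | 9β-(3-methylbut-2-enoyloxy)-8-oxo-10βH-eremophila-6,11-dien-3α-yl (E)-2-methylbut-2-enoate | C=C(C)C1=C[C@@]2(C)[C@H](CC[C@@H](OC(=O)/C(C)=C/C)[C@@H]2C)[C@@H](OC(=O)C=C(C)C)C1=O | intermediate
33 | copper 7,11-dienolate of 34 (copper on O8) | C=C(C)C=1C[C@@]2(C)[C@H](CC[C@@H](OC(=O)/C(C)=C/C)[C@@H]2C)[C@@H](OC(=O)C=C(C)C)C=1O[Cu] | intermediate (not isolated)
34 | (3R,4R,5R,7R,9R,10S)-9β-(3-methylbut-2-enoyloxy)-8-oxo-10βH-eremophil-11-en-3α-yl (E)-2-methylbut-2-enoate (CNP0375730.1) | C=C(C)[C@H]1C[C@@]2(C)[C@H](CC[C@@H](OC(=O)/C(C)=C/C)[C@@H]2C)[C@@H](OC(=O)C=C(C)C)C1=O | target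

Total step count: 19. Longest linear sequence: 19 steps (1 to 34); 15 and 31 are purchased reactants.

Least certain steps

Step 11 (key step). What may go wrong: poor discrimination between the two enone arms, with closure on the other arm giving the C5,C10 diepimer. The preference rests on a conformational bias estimated at only one to two kcal/mol (equatorial silyloxy group against an axial methyl). A second risk is slow insertion with competing hydrodeiodination of 20. Fallback (temporary oxygen tether; it uses the cis relationship of the 3α oxygen and C6 in the target), setting out from 19 and returning at 25: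
- Desilylation (HF·pyridine) would give the 3β-hydroxy dienone F1.
- Mitsunobu inversion with 4-nitrobenzoic acid would give the 3α 4-nitrobenzoate F2.
- K2CO3 in methanol would cleave the ester to the 3α-hydroxy dienone F3, which under the same conditions adds reversibly (5-exo oxa-Michael) to one enone arm to give the oxa-bridged enone F4. Only the adduct with the iodovinyl group and the remaining enone arm cis on the oxolane ring can cyclise; the other reverts through F3.
- The conditions of step 11 then find a single enone arm and would give the tricyclic ether F5, in which the O3–C6 bridge forces the C5 methyl cis to the C4 methyl.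
- DBU with tiglic anhydride and DMAP would open the β-alkoxy ketone by E1cB elimination and acylate the freed 3α oxygen, giving 25.

Step 13. What may go wrong: elimination of the activated allylic alcohol to the ring A 1,3-diene (H-4 can become anti-periplanar to the leaving group), or SN2′ attack at C1, because tiglate is a weak and hindered nucleophile. Fallback (inversion separated from acylation), setting out from 23 and returning at 25: Mitsunobu reaction with the more acidic 4-nitrobenzoic acid would give the 3α 4-nitrobenzoate F6; methanolysis (K2CO3, MeOH, 0 °C) would give the 3α alcohol F7, which may rest partly as its oxa-Michael adduct F5; tiglic anhydride with DMAP and DBU would acylate with retention, reopening any F5, to give 25.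

Step 19. What may go wrong: loss of control at C7. Protonation from the open β face gives the axial 7α epimer, and γ-protonation or base-mediated drift moves the double bond into conjugation as the isopropylidene ketone; slow reduction at the hindered C6 could also allow 1,2-reduction. Fallback (hydride delivery separated from protonation), setting out from 32 and returning at 34: RhCl(PPh3)3-catalysed 1,4-hydrosilylation with Et3SiH would give the triethylsilyl dienol ether F8, which is isolated and then cleaved with HF·pyridine at low temperature, so that C7 is protonated under non-basic conditions.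

Step 9. What may go wrong: sluggish Michael addition of the hindered enamine (the new quaternary C5 sits beside tertiary C4), with polymerisation of 15 taking over. Fallback (Lewis-acid activation of the acceptor in place of enamine activation of the donor), setting out from 14 and returning at 18: TMSOTf and Et3N would give the trimethylsilyl enol ether F9; Mukaiyama–Michael addition to 15 (BF3·OEt2, CH2Cl2, −78 °C) and aqueous work-up would give 17, here isolated; pyrrolidinium acetate would then effect the aldol condensation to 18.

Further compounds

F1 | step 11 | 4-[(2R,3R,4Z)-3-hydroxy-5-iodopent-4-en-2-yl]-4-methylcyclohexa-2,5-dien-1-one | O=C1C=CC(C)(C=C1)[C@@H](C)[C@@H](O)/C=C\I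
F2 | step 11 | (1Z,3S,4R)-1-iodo-4-(1-methyl-4-oxocyclohexa-2,5-dien-1-yl)pent-1-en-3-yl 4-nitrobenzoate | O=C1C=CC(C)(C=C1)[C@@H](C)[C@H](OC(=O)c1ccc(cc1)[N+](=O)[O-])/C=C\I
F3 | step 11 | 4-[(2R,3S,4Z)-3-hydroxy-5-iodopent-4-en-2-yl]-4-methylcyclohexa-2,5-dien-1-one | O=C1C=CC(C)(C=C1)[C@@H](C)[C@H](O)/C=C\I
F4 | step 11 | oxa-bridged enone: 3α,6α-epoxy-4β,5β-dimethyl-1,10-seco compound with a C9=C10 enone, C8 ketone and Z-iodovinyl group on C3 (target numbering) | O=C1C[C@@H]2O[C@H](/C=C\I)[C@H](C)[C@]2(C)C=C1
F5 | step 11 | (10βH)-3α,6α-epoxy-4β,5β-dimethyldecal-1-en-8-one | O=C1C[C@@H]2O[C@@H]3C=C[C@H](C1)[C@@]2(C)[C@H]3C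
F6 | step 13 | (10βH)-4β,5β-dimethyl-8-oxodecal-1,6-dien-3α-yl 4-nitrobenzoate | O=C1C=C[C@@]2(C)[C@H](C=C[C@@H](OC(=O)c3ccc(cc3)[N+](=O)[O-])[C@@H]2C)C1
F7 | step 13 | (10βH)-3α-hydroxy-4β,5β-dimethyldecal-1,6-dien-8-one | O=C1C=C[C@@]2(C)[C@H](C=C[C@@H](O)[C@@H]2C)C1
F8 | step 19 | triethylsilyl 7,11-dienol ether of 34 (silicon on O8) | C=C(C)C=1C[C@@]2(C)[C@H](CC[C@@H](OC(=O)/C(C)=C/C)[C@@H]2C)[C@@H](OC(=O)C=C(C)C)C=1O[Si](CC)(CC)CC
F9 | step 9 | trimethylsilyl enol ether of 14 | C[Si](C)(C)OC=C(C)[C@@H](C)[C@@H](O[Si](C)(C)C(C)(C)C)/C=C\I
A1 | alternative 1 | 2-ethenyl-3,3-dimethoxy-5,6-dimethylbicyclo[2.2.2]oct-5-en-2-ol, vinyl group syn to the C5=C6 bridge | C=C[C@@]1(O)[C@@H]2CC[C@@H](C(C)=C2C)C1(OC)OC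
A2 | alternative 1 | cis-fused 9,9-dimethoxy-4,5-dimethyloctal-3-en-8-one (target numbering) | O=C1CC[C@@]2(C)[C@H](CCC=C2C)C1(OC)OC
A3 | alternative 2 | (7E)-9-(tert-butyldimethylsilyloxy)-4-(4-methoxybenzyloxy)-7,8-dimethyl-5-(prop-1-en-2-yl)deca-1,7,9-trien-3-one | C=C(O[Si](C)(C)C(C)(C)C)/C(C)=C(C)/C[C@H](C(C)=C)[C@@H](OCc1ccc(OC)cc1)C(=O)C=C
A4 | alternative 2 | cis-fused 3-(tert-butyldimethylsilyloxy)-8-(4-methoxybenzyloxy)eremophila-3,11-dien-9-one | C=C(C)[C@H]1C[C@@]2(C)[C@H](CCC(O[Si](C)(C)C(C)(C)C)=C2C)C(=O)[C@@H]1OCc3ccc(OC)cc3
A5 | alternative 3 | cis-fused 7a-methylhexahydroindane-1,5-dione 5-ethylene ketal | O=C1CC[C@@H]2CC3(OCCO3)CC[C@]12C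
A6 | alternative 3 | cis-fused 8,8-ethylenedioxy-4,5-dimethyldecal-3-one (target numbering) | O=C1CC[C@@H]2CC3(OCCO3)CC[C@]2(C)[C@H]1C
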